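**Retrosynthetic overview**
1. Target 17 ⇐ bicyclo[3.3.1]nonane 15 (benzoyl on C1 next to C8, prenyl on C7 endo): a Mn(OAc)3/air radical cascade from the C3 enol radical forms C3–C2' (seven-membered bridge), C3'–C2'' (cyclopentane) and the C–O bond.
2. 15 ⇐ monocyclic acylphloroglucinol 12: cationic C8→C1 closure of ring B, with C3 blocked in the flask as its chloride so that only the benzoyl-bearing carbon can attack.
3. 12 ⇐ lactone ester 7 + diketone 10: polyketide-type Claisen/Dieckmann closure of ring A. 7 ⇐ (S)-lavandulol + dimethyl malonate + geranyl bromide (C5 set on a δ-lactone enolate); 10 ⇐ benzoylacetone + prenyl bromide.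
4. Ring order: ring A (trione) → ring B (bicyclo[3.3.1]) → seven-membered bridge → cyclopentane.
5. Locants: ring A = C1 (benzoyl), C2, C3 (prenyl C1''–C3''), C4, C5 (geranyl), C9; bridge C5–C6–C7–C8–C1; C1'–C3' = prenyl on C7. In these locants the target is 1S, 3S, 5R, 7R, 2'R, 2''S.

Assumption: (S)-(+)-lavandulol (1) is bought enantiopure (pheromone intermediate; racemic lavandulol is cheap and can be resolved by lipase acylation). Enols are drawn in one tautomeric form.

**Route**

Step 1
Reactants: 1 (S)-lavandulol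
Product: 2 (2R)-2-(2-hydroxypropan-2-yl)-5-methylhex-4-en-1-ol
Conditions: Co(acac)2 (10 mol%), PhSiH3, O2 (1 atm), i-PrOH, rt
Reagents that add atoms: dioxygen, O=O
Why: Mukaiyama hydration (hydrogen-atom transfer, Markovnikov) is faster at the 1,1-disubstituted isopropenyl group than at the trisubstituted alkene and gives the tertiary alcohol, while the stereocentre is untouched (S becomes R only through the priority change).

Step 2
Reactants: 2 (2R)-2-(2-hydroxypropan-2-yl)-5-methylhex-4-en-1-ol
Product: 3 (3S)-3-(iodomethyl)-2,6-dimethylhept-5-en-2-ol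
Conditions: I2, PPh3, imidazole, CH2Cl2, 0 °C
Reagents that add atoms: iodine, [I][I]
Why: Appel iodination converts the primary hydroxyl selectively at 0 °C because the tertiary hydroxyl does not form the alkoxyphosphonium salt, and no stereocentre is involved.

Step 3
Reactants: 3 (3S)-3-(iodomethyl)-2,6-dimethylhept-5-en-2-ol, 4 dimethyl malonate, 5 geranyl bromide
Product: 7 methyl (3R,5R)-3-[(2E)-3,7-dimethylocta-2,6-dien-1-yl]-6,6-dimethyl-5-(3-methylbut-2-en-1-yl)-2-oxooxane-3-carboxylate, via lactone ester 6 (not isolated)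
Conditions: 4, NaH (1.0 equiv), DMF, 0 °C; 3, 60 °C; NaH (1.1 equiv), rt; 5, 0 °C to rt
Reagents that add atoms: dimethyl malonate (4), COC(=O)CC(=O)OC; geranyl bromide (5), CC(C)=CCC/C(C)=C/CBr
Why: Malonate SN2 alkylation by the primary iodide, base-driven δ-lactonisation of the tertiary alkoxide onto one ester, then C-alkylation of the cyclic malonate enolate by geranyl bromide from the axial face (syn to the axial H at C5, anti to the pseudo-axial C6 methyl) sets the quaternary C3 with geranyl trans to prenyl by cyclic stereocontrol (about 5:1 expected, minor epimer removed by chromatography) and leaves the two carbonyl groups chemically different for step 5.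

Step 4
Reactants: 8 benzoylacetone, 9 prenyl bromide
Product: 10 7-methyl-1-phenyloct-6-ene-1,3-dione
Conditions: LiN(i-Pr)2 (2.1 equiv), THF, −78 to 0 °C; 9, −78 °C to rt; aq. HCl
Reagents that add atoms: prenyl bromide (9), CC(C)=CCBr
Why: Alkylation of a 1,3-diketone dianion (Hauser-type) takes place only at the terminal, more basic carbanion, and no stereocentre is formed.

Step 5
Reactants: 7 lactone ester from step 3, 10 7-methyl-1-phenyloct-6-ene-1,3-dione
Product: 12 (6R)-2-benzoyl-6-[(2E)-3,7-dimethylocta-2,6-dien-1-yl]-3,5-dihydroxy-6-[(2R)-2-(2-hydroxypropan-2-yl)-5-methylhex-4-en-1-yl]-4-(3-methylbut-2-en-1-yl)cyclohexa-2,4-dien-1-one, via triketo lactone 11 (not isolated)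
Conditions: 10, LiN(i-Pr)2 (3.2 equiv), THF, −78 to 0 °C; 7, −78 °C to rt, then 45 °C; aq. HCl
Reagents that add atoms: diketone 10, CC(C)=CCCC(=O)CC(=O)c1ccccc1
Why: Claisen acylation of the terminal diketone carbanion on the exposed methyl ester (the lactone carbonyl is shielded by the gem-dimethyl group and the quaternary α-carbon) followed by Dieckmann closure of the central carbanion onto the lactone carbonyl (polyketide-type Claisen cyclisation) builds ring A and frees the tertiary alcohol, and this order of the two acylations carries the C3 configuration of 7 into the non-epimerisable ring centre C5 (6R in 12).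

Step 6
Reactants: 12 monocyclic acylphloroglucinol from step 5
Product: 15 (1R,5R,7R)-1-benzoyl-5-[(2E)-3,7-dimethylocta-2,6-dien-1-yl]-4-hydroxy-8,8-dimethyl-3,7-bis(3-methylbut-2-en-1-yl)bicyclo[3.3.1]non-3-ene-2,9-dione (7-prenyl endo), via chloro monocycle 13 (not isolated), via chloro bicycle 14 (not isolated)
Conditions: N-chlorosuccinimide (1.0 equiv), CH2Cl2, −20 °C; Bi(OTf)3 (10 mol%), −20 to 0 °C; PPh3, THF–H2O, rt
Reagents that add atoms: none
Why: Proposed new method: the most nucleophilic enol carbon of 12 (C3, between two C–O carbons) is chlorinated first so that in 13 only the benzoyl-bearing C1 stays enolisable, then Bi(OTf)3 ionises the tertiary alcohol (O-capture reversible, C-capture not) and the C8 cation is taken by C1 on the face that carries the side chain, which closes ring B, sets C1 through the bridge and, because C5 and C7 are already fixed as in 7, forces the C7 prenyl group endo through a boat-like closure, and finally PPh3 removes the chlorine by halophilic attack to give enol 15; the closest known reaction types are the biomimetic cationic cyclisation of dearomatised acylphloroglucinols, the Bi(OTf)3-catalysed dehydrative alkylation of 1,3-dicarbonyl compounds by alcohols and the phosphine dehalogenation of 2-halo-1,3-diketones.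

Step 7
Reactants: 15 bicyclic enol from step 6
Product: 17 target CNP0164095.2 (homoadamantane tetracycle; SMILES in the list), via tertiary hydroperoxide 16 (not isolated)
Conditions: Mn(OAc)3·2H2O (20 mol%), AcOH, air (1 atm), rt, high dilution; PPh3 (1.2 equiv)
Reagents that add atoms: dioxygen, O=O
Why: Mn(OAc)3 oxidative radical cyclisation with aerobic termination: trivalent manganese oxidises the C2–C4 enol to the C3 radical, which adds 7-exo to the endo prenyl alkene through the bridge twist that keeps C2' away from the C8 gem-dimethyl group (CMe2 terminus outward, H toward C6; sets C3 through the cage and C2' as R), the tertiary C3' radical then closes 5-exo onto the C3 prenyl group with the new CMe2 radical trans to C1' on the less hindered face (Beckwith-type chair; sets C2'' as S), O2 traps that radical and PPh3 reduces hydroperoxide 16 to the tertiary alcohol.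

**Compound list**
1 | (S)-lavandulol, (2S)-5-methyl-2-(prop-1-en-2-yl)hex-4-en-1-ol | OC[C@@H](CC=C(C)C)C(C)=C | starting material
2 | (2R)-2-(2-hydroxypropan-2-yl)-5-methylhex-4-en-1-ol | OC[C@@H](CC=C(C)C)C(C)(C)O | intermediate
3 | (3S)-3-(iodomethyl)-2,6-dimethylhept-5-en-2-ol | IC[C@@H](CC=C(C)C)C(C)(C)O | intermediate
4 | dimethyl malonate | COC(=O)CC(=O)OC | starting material
5 | geranyl bromide, (2E)-1-bromo-3,7-dimethylocta-2,6-diene | CC(C)=CCC/C(C)=C/CBr | starting material
6 | methyl (5R)-6,6-dimethyl-5-(3-methylbut-2-en-1-yl)-2-oxooxane-3-carboxylate (both C3 epimers, enolisable) | COC(=O)C1C[C@@H](CC=C(C)C)C(C)(C)OC1=O | intermediate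
7 | methyl (3R,5R)-3-[(2E)-3,7-dimethylocta-2,6-dien-1-yl]-6,6-dimethyl-5-(3-methylbut-2-en-1-yl)-2-oxooxane-3-carboxylate (geranyl trans to prenyl) | COC(=O)[C@@]1(C/C=C(\C)CCC=C(C)C)C[C@@H](CC=C(C)C)C(C)(C)OC1=O | intermediate
8 | benzoylacetone, 1-phenylbutane-1,3-dione | CC(=O)CC(=O)c1ccccc1 | starting material
9 | prenyl bromide, 1-bromo-3-methylbut-2-ene | CC(C)=CCBr | starting material
10 | 7-methyl-1-phenyloct-6-ene-1,3-dione | CC(C)=CCCC(=O)CC(=O)c1ccccc1 | intermediate
11 | (3R,5R)-3-[(2E)-3,7-dimethylocta-2,6-dien-1-yl]-6,6-dimethyl-3-[2-(3-methylbut-2-en-1-yl)-3,5-dioxo-5-phenylpentanoyl]-5-(3-methylbut-2-en-1-yl)oxan-2-one | CC(C)=CCC(C(=O)CC(=O)c1ccccc1)C(=O)[C@@]2(C/C=C(\C)CCC=C(C)C)C[C@@H](CC=C(C)C)C(C)(C)OC2=O | intermediate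
12 | (6R)-2-benzoyl-6-[(2E)-3,7-dimethylocta-2,6-dien-1-yl]-3,5-dihydroxy-6-[(2R)-2-(2-hydroxypropan-2-yl)-5-methylhex-4-en-1-yl]-4-(3-methylbut-2-en-1-yl)cyclohexa-2,4-dien-1-one | O=C1C(C(=O)c2ccccc2)=C(O)C(CC=C(C)C)=C(O)[C@@]1(C/C=C(\C)CCC=C(C)C)C[C@@H](CC=C(C)C)C(C)(C)O | intermediate
13 | 4-chloro derivative of 12: 2-benzoyl-4-chloro-3-hydroxy-4-(3-methylbut-2-en-1-yl)cyclohex-2-ene-1,5-dione carrying the same two C6 substituents in the same configuration (both C4 epimers) | O=C1C(C(=O)c2ccccc2)=C(O)C(Cl)(CC=C(C)C)C(=O)[C@@]1(C/C=C(\C)CCC=C(C)C)C[C@@H](CC=C(C)C)C(C)(C)O | intermediate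
14 | 3-chloro-2,4,9-trione form of 15: 1-benzoyl-3-chloro-5-geranyl-8,8-dimethyl-3,7-bis(3-methylbut-2-en-1-yl)bicyclo[3.3.1]nonane-2,4,9-trione, C1, C5 and C7 as in 15 (both C3 epimers) | CC(C)=CCC/C(C)=C/C[C@@]12C[C@@H](CC=C(C)C)C(C)(C)[C@](C(=O)c3ccccc3)(C2=O)C(=O)C(Cl)(CC=C(C)C)C1=O | intermediate
15 | (1R,5R,7R)-1-benzoyl-5-[(2E)-3,7-dimethylocta-2,6-dien-1-yl]-4-hydroxy-8,8-dimethyl-3,7-bis(3-methylbut-2-en-1-yl)bicyclo[3.3.1]non-3-ene-2,9-dione (7-prenyl endo) | CC(C)=CCC/C(C)=C/C[C@@]12C[C@@H](CC=C(C)C)C(C)(C)[C@](C(=O)c3ccccc3)(C2=O)C(=O)C(CC=C(C)C)=C1O | intermediate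
16 | hydroperoxide of the target (2-hydroperoxypropan-2-yl in place of 2-hydroxypropan-2-yl) | CC(C)=CCC/C(C)=C/C[C@@]12C[C@H]3C[C@@H]4C(C)(C)[C@@H](C(C)(C)OO)C[C@]4(C1=O)C(=O)[C@@](C(=O)c1ccccc1)(C2=O)C3(C)C | intermediate
17 | CNP0164095.2: 1-benzoyl-5-geranyl homoadamantane trione (tetracyclo[7.3.1.1^{3,11}.0^{3,7}]tetradecane-2,12,14-trione core) with fused gem-dimethylcyclopentane bearing 2-hydroxypropan-2-yl | CC(C)=CCC/C(C)=C/C[C@@]12C[C@H]3C[C@@H]4C(C)(C)[C@@H](C(C)(C)O)C[C@]4(C1=O)C(=O)[C@@](C(=O)c1ccccc1)(C2=O)C3(C)C | target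

**Totals and risks**
Total steps: 7. Longest linear sequence: 6 (steps 1, 2, 3, 5, 6, 7); step 4 is a one-step side branch.

Most likely to fail, in order:

Step 6. The chlorination may not be clean at C3, and the cation may end in O-capture, in capture by the proximal geranyl alkene, or in a 1,2-hydride shift that scrambles C7; the forced boat-like closure is also slow. Fallback, setting out from 12 and returning at 15: block C3 through oxygen instead of chlorine. Methylate the non-chelated enol hydroxyl of 12 with TMSCHN2 to the 5-O-methyl enol ether F1. Ionise the tertiary alcohol irreversibly under base (MsCl, Et3N, CH2Cl2, 0 °C) so that the chelated triketonate carbon is the only anionic carbon nucleophile, giving the bicyclic vinylogous methyl ester F2. Cleave the methyl ether with LiCl in DMSO at 120 °C to reach 15.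

Step 7. O2 may intercept the C3' radical before the 5-exo closure, or the wrong C2' epimer may dominate. Fallback, setting out from 15 and returning at 17: run the cascade without air with stoichiometric Mn(OAc)3 and Cu(OAc)2 in degassed AcOH, so that divalent copper ends the cascade by oxidative elimination to the isopropenyl tetracycle F3. Then hydrate the isopropenyl group selectively (Co(acac)2, PhSiH3, O2, as in step 1) to 17. This fallback does not correct a wrong C2' epimer.

Step 5. The hindered methyl ester may not acylate the dianion, or the dianion may open the lactone first, which would invert C5. Fallback, setting out from 7 and returning at 12: cleave only the methyl ester with Me3SnOH to the lactone acid F4 and convert it with oxalyl chloride to the acid chloride F5. Acylate the dilithio dianion of 10 at −78 °C to isolated 11, then close ring A in a separate Dieckmann step (NaH, THF) to 12.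

**Further compounds**
F1 | step 6 | 5-O-methyl enol ether of 12, (6R)-2-benzoyl-3-hydroxy-5-methoxy analogue | O=C1C(C(=O)c2ccccc2)=C(O)C(CC=C(C)C)=C(OC)[C@@]1(C/C=C(\C)CCC=C(C)C)C[C@@H](CC=C(C)C)C(C)(C)O
F2 | step 6 | 4-O-methyl ether of 15, (1R,5R,7R)-1-benzoyl-4-methoxy bicyclo[3.3.1]non-3-ene-2,9-dione analogue | CC(C)=CCC/C(C)=C/C[C@@]12C[C@@H](CC=C(C)C)C(C)(C)[C@](C(=O)c3ccccc3)(C2=O)C(=O)C(CC=C(C)C)=C1OC
F3 | step 7 | isopropenyl analogue of the target (prop-1-en-2-yl in place of 2-hydroxypropan-2-yl) | CC(C)=CCC/C(C)=C/C[C@@]12C[C@H]3C[C@@H]4C(C)(C)[C@@H](C(C)=C)C[C@]4(C1=O)C(=O)[C@@](C(=O)c1ccccc1)(C2=O)C3(C)C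
F4 | step 5 | (3R,5R)-3-[(2E)-3,7-dimethylocta-2,6-dien-1-yl]-6,6-dimethyl-5-(3-methylbut-2-en-1-yl)-2-oxooxane-3-carboxylic acid | OC(=O)[C@@]1(C/C=C(\C)CCC=C(C)C)C[C@@H](CC=C(C)C)C(C)(C)OC1=O
F5 | step 5 | acid chloride of F4, (3S,5R)-3-geranyl-6,6-dimethyl-5-prenyl-2-oxooxane-3-carbonyl chloride | ClC(=O)[C@@]1(C/C=C(\C)CCC=C(C)C)C[C@@H](CC=C(C)C)C(C)(C)OC1=O
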